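**Plan**
- Feature: the side chain (numbered C1' to C17' from the ring) has one isolated cis double bond, C8'=C9', flanked on both sides only by unbranched CH2 groups. The resorcinol, the only ring, is bought intact, so the two sp2 carbons can be supplied as acetylene.
- Cuts: C9'–C10' and C7'–C8' together, giving a C10'–C17' alkyl nucleophile, C2H2 and a C1'–C7' alkyl iodide. Then aryl–C1' in the iodide and C14'–C15' in the nucleophile.
- Forward: an aryl Grignard reagent, 1,7-dibromoheptane and halide exchange give the iodide. Epoxide opening, silylation, hydroboration, bromination and magnesium insertion give the nucleophile. Both chains are joined through acetylene in one flask, then one acid step removes all three protecting groups. No ring is formed.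
- Stereochemistry: C16' (S) comes from (S)-propylene oxide, which is opened at its CH2 so the C–O bond of the stereocentre is never touched. The Z geometry comes from syn carbometallation followed by alkylation with retention.

Key step: step 9

Remark: Grignard reagent 15 counts as the product of its own step because it is made as a stock solution and titrated; step 9 needs copper and magnesium in a one-to-one ratio.

Step 1
Reactants: 1 5-bromoresorcinol
Product: 2 1-bromo-3,5-bis(methoxymethoxy)benzene
Conditions: MOMCl (2.6 equiv), iPr2NEt (3 equiv), CH2Cl2, 0 °C → rt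
Reagents that add atoms: chloromethyl methyl ether (MOMCl), COCCl
Why: Base-mediated O-alkylation of both phenols with the reactive chloromethyl ether (MOM acetal formation) masks the acidic OH groups, which would quench every later organometallic reagent, as acetals inert to Mg, Cu and iodide.

Step 2
Reactants: 2 1-bromo-3,5-bis(methoxymethoxy)benzene; 3 1,7-dibromoheptane
Product: 5 1-(7-bromoheptyl)-3,5-bis(methoxymethoxy)benzene, via aryl Grignard reagent 4 (not isolated)
Conditions: Mg, I2 (cat.), THF, reflux; then added to 3 (4 equiv), Li2CuCl4 (5 mol %), THF, −10 °C → rt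
Reagents that add atoms: none
Why: Copper-catalysed (Kochi-type) sp2–sp3 cross-coupling of an aryl Grignard reagent with a primary alkyl bromide forms aryl–C1', a large excess of the symmetrical dibromide suppresses the second substitution, and the surplus is removed by distillation.

Step 3
Reactants: 5 1-(7-bromoheptyl)-3,5-bis(methoxymethoxy)benzene
Product: 6 1-(7-iodoheptyl)-3,5-bis(methoxymethoxy)benzene
Conditions: NaI (3 equiv), acetone, reflux
Reagents that add atoms: NaI, [Na+].[I-]
Why: Finkelstein halide exchange, an SN2 reaction driven by precipitation of NaBr from acetone, installs the softer and better leaving group that an alkenylcopper needs, and the neutral medium leaves the acetals untouched.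

Step 4
Reactants: 7 5-bromopent-1-ene; 8 (S)-propylene oxide
Product: 10 (S)-oct-7-en-2-ol, via pent-4-enylmagnesium bromide 9 (not isolated)
Conditions: Mg, THF, 25–40 °C; then CuI (10 mol %), 8, THF, −30 → 0 °C
Reagents that add atoms: none
Why: Copper-catalysed Grignard opening of a terminal epoxide is an SN2 attack at the less hindered CH2, which forms C14'–C15' and leaves the C–O bond of the stereocentre intact, so C16' keeps the S configuration of 8.

Step 5
Reactants: 10 (S)-oct-7-en-2-ol
Product: 11 (S)-tert-butyldimethyl(oct-7-en-2-yloxy)silane
Conditions: TBSCl (1.2 equiv), imidazole (2.5 equiv), DMF, rt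
Reagents that add atoms: tert-butyldimethylsilyl chloride (TBSCl), C[Si](C)(Cl)C(C)(C)C
Why: Imidazole-promoted silylation of the secondary alcohol, which does not involve the stereocentre, gives an ether that withstands borane, alkaline peroxide, Appel conditions, magnesium and organocopper reagents yet is cleaved by acid at the end.

Step 6
Reactants: 11 (S)-tert-butyldimethyl(oct-7-en-2-yloxy)silane
Product: 13 (S)-7-(tert-butyldimethylsilyloxy)octan-1-ol, via B-alkyl-9-BBN adduct 12 (not isolated)
Conditions: 9-BBN (1.3 equiv), THF, 0 °C → rt; then aq NaOH, H2O2 (30 %), 0 °C → rt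
Reagents that add atoms: hydrogen peroxide, OO
Why: Brown hydroboration with the bulky 9-BBN places boron on the terminal carbon (anti-Markovnikov), and alkaline peroxide oxidation then replaces boron by OH without affecting the silyl ether.

Step 7
Reactants: 13 (S)-7-(tert-butyldimethylsilyloxy)octan-1-ol
Product: 14 (S)-(8-bromooctan-2-yloxy)(tert-butyl)dimethylsilane
Conditions: CBr4 (1.2 equiv), PPh3 (1.3 equiv), CH2Cl2, 0 °C
Reagents that add atoms: carbon tetrabromide, BrC(Br)(Br)Br
Why: In the Appel reaction the alkoxyphosphonium ion of the primary alcohol is displaced by bromide in an SN2 step under essentially neutral conditions that spare the secondary silyl ether.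

Step 8
Reactants: 14 (S)-(8-bromooctan-2-yloxy)(tert-butyl)dimethylsilane
Product: 15 (S)-[7-(tert-butyldimethylsilyloxy)octyl]magnesium bromide (ethereal solution, titrated and used at once)
Conditions: Mg turnings, I2 (cat.), Et2O, reflux
Reagents that add atoms: magnesium, [Mg]
Why: Insertion of magnesium into a primary C–Br bond (Grignard formation) tolerates the silyl ether, and diethyl ether is chosen because carbocupration by magnesium-derived alkylcopper reagents runs best in it.

Step 9
Reactants: 15 (S)-[7-(tert-butyldimethylsilyloxy)octyl]magnesium bromide; 16 acetylene; 6 1-(7-iodoheptyl)-3,5-bis(methoxymethoxy)benzene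
Product: 19 tert-butyl({(2S,9Z)-17-[3,5-bis(methoxymethoxy)phenyl]heptadec-9-en-2-yl}oxy)dimethylsilane (fully protected Hansfordiol E), via alkylcopper 17 (not isolated), via (Z)-alkenylcopper 18 (not isolated)
Conditions: CuBr·SMe2 (1.0 equiv per 15), Et2O/Me2S, −45 °C; 16 (1.05 equiv, acetone-free, metered by gas burette), −50 → −25 °C; HMPA, P(OEt)3, then 6 (0.7 equiv) in THF, −40 °C → rt
Reagents that add atoms: none
Why: Transmetallation of 15 with CuBr·SMe2 gives the monovalent alkylcopper 17, whose C–Cu bond adds across acetylene through a four-centre syn insertion (Normant carbocupration), forming C9'–C10' and placing the chain and the copper cis in 18. With HMPA and P(OEt)3 present to break up aggregates and stabilise the metal, 18 attacks the primary C–I bond of 6, most plausibly by oxidative addition to a trivalent copper species and reductive elimination with retention at the sp2 carbon, forming C7'–C8'. Carbocupration of acetylene by a primary alkylcopper followed by alkylation with a primary alkyl iodide is established chemistry for (Z)-1,2-dialkylethenes of the insect-pheromone type, so this is a known reaction applied to new partners. No ring closes and no stereocentre is created; the only new stereochemical element is the Z double bond, fixed by the syn addition and by the configurational stability of the alkenylcopper at low temperature, while C16' is a remote spectator. The step needs a single insertion, secured by metering in about one equivalent of acetylene and staying at or below −25 °C, where an alkenylcopper adds to a further acetylene much more slowly than the alkylcopper adds to the first. It also needs chemoselectivity, and the partners offer only one electrophilic site, the unbranched primary iodide, because the silyl ether, the acetals and the arene are inert to organocopper reagents.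

Step 10
Reactants: 19 fully protected Hansfordiol E
Product: 20 Hansfordiol E, 5-[(8Z,16S)-16-hydroxyheptadec-8-en-1-yl]benzene-1,3-diol
Conditions: HCl (1.25 M in MeOH), 40 °C
Reagents that add atoms: none
Why: Acid-catalysed transacetalisation of both aryl MOM ethers and methanolysis of the secondary silyl ether run under the same mild conditions, in which excess methanol captures the methoxymethyl cation as dimethoxymethane and neither the isolated Z alkene nor the C16' carbinol is affected.

**Compound list**
1 | 5-bromoresorcinol (5-bromobenzene-1,3-diol) | Oc1cc(O)cc(Br)c1 | starting material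
2 | 1-bromo-3,5-bis(methoxymethoxy)benzene | COCOc1cc(Br)cc(OCOC)c1 | intermediate
3 | 1,7-dibromoheptane | BrCCCCCCCBr | starting material
4 | 3,5-bis(methoxymethoxy)phenylmagnesium bromide | COCOc1cc([Mg]Br)cc(OCOC)c1 | intermediate
5 | 1-(7-bromoheptyl)-3,5-bis(methoxymethoxy)benzene | BrCCCCCCCc1cc(OCOC)cc(OCOC)c1 | intermediate
6 | 1-(7-iodoheptyl)-3,5-bis(methoxymethoxy)benzene | ICCCCCCCc1cc(OCOC)cc(OCOC)c1 | intermediate
7 | 5-bromopent-1-ene | C=CCCCBr | starting material
8 | (S)-propylene oxide | C[C@H]1CO1 | starting material
9 | pent-4-enylmagnesium bromide | C=CCCC[Mg]Br | intermediate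
10 | (S)-oct-7-en-2-ol | C[C@H](O)CCCCC=C | intermediate
11 | (S)-tert-butyldimethyl(oct-7-en-2-yloxy)silane | C[C@H](O[Si](C)(C)C(C)(C)C)CCCCC=C | intermediate
12 | 9-[(S)-7-(tert-butyldimethylsilyloxy)octyl]-9-borabicyclo[3.3.1]nonane | C[C@H](O[Si](C)(C)C(C)(C)C)CCCCCCB1C2CCCC1CCC2 | intermediate
13 | (S)-7-(tert-butyldimethylsilyloxy)octan-1-ol | C[C@H](O[Si](C)(C)C(C)(C)C)CCCCCCO | intermediate
14 | (S)-(8-bromooctan-2-yloxy)(tert-butyl)dimethylsilane | C[C@H](O[Si](C)(C)C(C)(C)C)CCCCCCBr | intermediate
15 | (S)-[7-(tert-butyldimethylsilyloxy)octyl]magnesium bromide | C[C@H](O[Si](C)(C)C(C)(C)C)CCCCCC[Mg]Br | intermediate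
16 | acetylene | C#C | starting material
17 | (S)-[7-(tert-butyldimethylsilyloxy)octyl]copper (present as its MgBr2·SMe2 complex) | C[C@H](O[Si](C)(C)C(C)(C)C)CCCCCC[Cu] | intermediate
18 | [(1Z,9S)-9-(tert-butyldimethylsilyloxy)dec-1-en-1-yl]copper | C[C@H](O[Si](C)(C)C(C)(C)C)CCCCCC/C=C\[Cu] | intermediate
19 | tert-butyl({(2S,9Z)-17-[3,5-bis(methoxymethoxy)phenyl]heptadec-9-en-2-yl}oxy)dimethylsilane | C[C@H](O[Si](C)(C)C(C)(C)C)CCCCCC/C=C\CCCCCCCc1cc(OCOC)cc(OCOC)c1 | intermediate
20 | Hansfordiol E, 5-[(8Z,16S)-16-hydroxyheptadec-8-en-1-yl]benzene-1,3-diol | C[C@H](O)CCCCCC/C=C\CCCCCCCc1cc(O)cc(O)c1 | target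

**Step count**
Total step count: 10.
Longest linear sequence: 7 steps (steps 4, 5, 6, 7, 8, 9 and 10). The aryl branch (steps 1 to 3) joins at step 9.

**Steps most likely to fail**

Step 9. The alkylcopper may decay by β-hydride loss before it has inserted. A second acetylene may insert. The alkenylcopper may dimerise or protonate while the slow substitution of an unactivated iodide is still under way. The fallback sets out from bromide 14, so steps 8 and 9 are both bypassed, and uses the same two-carbon unit as a nucleophile at both ends. LiC≡CH·H2NCH2CH2NH2 in DMSO at rt displaces the bromide to give the terminal alkyne (S)-tert-butyl(dec-9-yn-2-yloxy)dimethylsilane F1. n-BuLi in THF at −78 °C turns F1 into its lithium acetylide F2. Alkylation of F2 with iodide 6 in THF/DMPU gives the internal alkyne (S)-tert-butyl({17-[3,5-bis(methoxymethoxy)phenyl]heptadec-9-yn-2-yl}oxy)dimethylsilane F3. Lindlar semihydrogenation (H2, Pd/CaCO3 poisoned with Pb(OAc)2, quinoline, hexane) adds hydrogen syn and comes back to the route at 19.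

Step 2. The aryl group may transfer sluggishly from copper. The Grignard reagent may homocouple. The product bromide may be substituted a second time despite the excess of dibromide. The fallback sets out from 2 and builds the chain by palladium catalysis. Sonogashira coupling with commercial hept-6-yn-1-ol (PdCl2(PPh3)2, CuI, Et3N, 70 °C) gives 7-[3,5-bis(methoxymethoxy)phenyl]hept-6-yn-1-ol F4. Full hydrogenation (H2, Pd/C, EtOAc) gives 7-[3,5-bis(methoxymethoxy)phenyl]heptan-1-ol F5. Iodination with I2, PPh3 and imidazole in CH2Cl2 comes back to the route at 6, which makes step 3 unnecessary.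

Step 10. The liberated, very electron-rich resorcinol may be attacked on the ring by formaldehyde-derived cations released from the acetals. Longer acid exposure to finish the cleavage may start to isomerise or hydrochlorinate the alkene. The fallback sets out from 19 and removes the two kinds of protecting group separately, by mechanisms that never leave a free oxocarbenium ion next to the free resorcinol. Bu4NF in THF cleaves the Si–O bond to give (2S,9Z)-17-[3,5-bis(methoxymethoxy)phenyl]heptadec-9-en-2-ol F6. ZnBr2 with n-PrSH in CH2Cl2 at 0 °C then transfers each methoxymethyl unit directly to sulfur. This comes back to the route at 20.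

**Further compounds**
F1 | step 9 | (S)-tert-butyl(dec-9-yn-2-yloxy)dimethylsilane | C[C@H](O[Si](C)(C)C(C)(C)C)CCCCCCC#C
F2 | step 9 | lithium acetylide of F1, [(S)-9-(tert-butyldimethylsilyloxy)dec-1-yn-1-yl]lithium | C[C@H](O[Si](C)(C)C(C)(C)C)CCCCCCC#C[Li]
F3 | step 9 | (S)-tert-butyl({17-[3,5-bis(methoxymethoxy)phenyl]heptadec-9-yn-2-yl}oxy)dimethylsilane | C[C@H](O[Si](C)(C)C(C)(C)C)CCCCCCC#CCCCCCCCc1cc(OCOC)cc(OCOC)c1
F4 | step 2 | 7-[3,5-bis(methoxymethoxy)phenyl]hept-6-yn-1-ol | OCCCCCC#Cc1cc(OCOC)cc(OCOC)c1
F5 | step 2 | 7-[3,5-bis(methoxymethoxy)phenyl]heptan-1-ol | OCCCCCCCc1cc(OCOC)cc(OCOC)c1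
F6 | step 10 | (2S,9Z)-17-[3,5-bis(methoxymethoxy)phenyl]heptadec-9-en-2-ol | C[C@H](O)CCCCCC/C=C\CCCCCCCc1cc(OCOC)cc(OCOC)c1
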